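**Retrosynthetic overview**
1. Target ⇒ C4–C5 bond by intramolecular Nozaki–Hiyama–Kishi (NHK) alkenylation of a C5 aldehyde with the C4 vinyl bromide. This closes the 10-membered carbocycle last; the C8 methacrylate is installed beforehand.
2. The macrocycle precursor ⇒ Cr-mediated γ-selective allylation (C7–C8). It joins butenolide W (5, from (S)-5-hydroxymethylbutenolide; supplies C5–C7, C11–C13 and the C6 stereocentre) to furanone aldehyde E (19; supplies C8–C10, C14, C1–C4, C15).
3. E ⇐ Cu-box Mukaiyama aldol on a pyruvoyl Weinreb amide (sets C10), then Fukuyama reduction and acetalisation, alkynyl addition, 5-endo-dig oxa-Michael to the 3(2H)-furanone, and acetal hydrolysis.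
4. Ring order: furanone (in E), α-methylene-γ-lactone (during the allylation), 10-membered carbocycle (last).

Assumptions: commercial (S)-5-hydroxymethylbutenolide has the C6 configuration needed. (R,R)-tBu-box·Cu(OTf)2 is assumed to give the (R)-carbinol at C10; use the (S,S) ligand if the opposite sense is found. The Cr allylation is assumed to give the 4,5-trans/anti adduct.

---

**Step 1**
Reactants: 1, (S)-5-(hydroxymethyl)furan-2(5H)-one
Product: 2, (S)-5-[(TBDPS-oxy)methyl]furan-2(5H)-one
Conditions: TBDPSCl, imidazole, DMF, 23 °C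
Reagents that add atoms: TBDPSCl, `CC(C)(C)[Si](Cl)(c1ccccc1)c1ccccc1`
Why: Silylation of the primary alcohol; the C6 stereocentre is untouched (chiral-pool source of C6).

**Step 2**
Reactants: 2
Product: 3, (S)-3-bromo-5-[(TBDPS-oxy)methyl]furan-2(5H)-one
Conditions: Br2, CH2Cl2, 0 °C; then Et3N, 0 °C
Reagents that add atoms: Br2, `BrBr`
Why: Bromine adds across the enone C=C and Et3N eliminates HBr, giving the α-bromobutenolide (addition–elimination); the γ-stereocentre is not involved.

**Step 3**
Reactants: 3
Product: 4, (S)-5-[(TBDPS-oxy)methyl]-3-methylfuran-2(5H)-one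
Conditions: MeZnCl, Pd(PPh3)4 (5 mol %), THF, 0→23 °C
Reagents that add atoms: methylzinc chloride, `C[Zn]Cl`
Why: Negishi coupling replaces the vinyl bromide with methyl under non-basic conditions, which avoids γ-epimerisation.

**Step 4**
Reactants: 4
Product: 5, (S)-3-(bromomethyl)-5-[(TBDPS-oxy)methyl]furan-2(5H)-one (fragment W)
Conditions: NBS (1.05 equiv), AIBN (cat.), PhCF3, 80 °C
Reagents that add atoms: NBS, `O=C1CCC(=O)N1Br`
Why: Wohl–Ziegler radical bromination of the α-methyl group gives the allylic bromide needed for Cr-allylation; no stereocentre is formed.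

**Step 5**
Reactants: 6, pyruvic acid
Product: 7, N-methoxy-N-methyl-2-oxopropanamide
Conditions: CDI, CH2Cl2, 0 °C; then MeNH(OMe)·HCl, 23 °C
Reagents that add atoms: N,O-dimethylhydroxylamine hydrochloride, `CNOC.Cl`
Why: Acyl-imidazolide aminolysis gives the Weinreb amide, a bidentate α-keto acceptor that can chelate Cu(II).

**Step 6**
Reactants: 8, S-tert-butyl ethanethioate
Product: 9, {[1-(tert-butylsulfanyl)ethenyl]oxy}trimethylsilane
Conditions: LDA, THF, −78 °C; then TMSCl
Reagents that add atoms: TMSCl, `C[Si](C)(C)Cl`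
Why: Kinetic enolisation and O-silylation give the silyl ketene thioacetal, the Mukaiyama nucleophile.

**Step 7**
Reactants: 7 and 9
Product: 10, S-tert-butyl (3R)-3-hydroxy-4-[methoxy(methyl)amino]-3-methyl-4-oxobutanethioate
Conditions: (R,R)-tBu-box·Cu(OTf)2 (10 mol %), CH2Cl2, −78 °C; then 1 M HCl, THF
Reagents that add atoms: none
Why: Cu(II)-box-catalysed Mukaiyama aldol, where the chiral bidentate Cu chelate of the keto-amide blocks one face, sets the C10 quaternary carbinol; the aqueous acid removes the O-TMS group.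

**Step 8**
Reactants: 10
Product: 11, (2R)-2-hydroxy-N-methoxy-N,2-dimethyl-4-oxobutanamide
Conditions: Et3SiH, 10% Pd/C, acetone, 23 °C
Reagents that add atoms: none (H only)
Why: Fukuyama reduction converts the thioester to the aldehyde (C8) and leaves the Weinreb amide intact; C10 is not touched. Use the product at once.

**Step 9**
Reactants: 11
Product: 12, (2R)-4,4-dimethoxy-2-hydroxy-N-methoxy-N,2-dimethylbutanamide
Conditions: HC(OMe)3, MeOH, PPTS (cat.), 23 °C
Reagents that add atoms: trimethyl orthoformate, `COC(OC)OC`; methanol, `CO`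
Why: Acetalisation masks the aldehyde (and prevents retro-aldol or dehydration) before organometallic chemistry; no stereocentre is involved.

**Step 10**
Reactants: 13, 1,1-dibromoethene; 14, trimethylsilylacetylene
Product: 15, (3-bromobut-3-en-1-yn-1-yl)trimethylsilane
Conditions: Pd(PPh3)2Cl2 (3 mol %), CuI (6 mol %), i-Pr2NH, THF, 23 °C (13 in excess)
Reagents that add atoms: none
Why: Chemoselective mono-Sonogashira coupling of the gem-dibromide gives the 2-bromo-1,3-enyne (the C2–C4 unit).

**Step 11**
Reactants: 15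
Product: 16, 2-bromobut-1-en-3-yne
Conditions: K2CO3, MeOH, 0 °C (product carried as an Et2O solution)
Reagents that add atoms: none (H only)
Why: Protodesilylation of the alkynyl–TMS bond gives the terminal enyne.

**Step 12**
Reactants: 12 and 16
Product: 17, (3R)-7-bromo-3-hydroxy-1,1-dimethoxy-3-methyloct-7-en-5-yn-4-one
Conditions: 16 + EtMgBr (1 equiv), THF, 0 °C (alkynyl-MgBr); add 12 (alkynyl-MgBr ≥3 equiv), 0→23 °C
Reagents that add atoms: none (EtMgBr only deprotonates)
Why: Weinreb ketone synthesis through a stable chelated tetrahedral intermediate gives the α-hydroxy ynone (C1–C3); C10 is retained.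

**Step 13**
Reactants: 17
Product: 18, (2R)-5-(1-bromoethenyl)-2-(2,2-dimethoxyethyl)-2-methylfuran-3(2H)-one
Conditions: DBU (20 mol %), CH2Cl2, 0→23 °C
Reagents that add atoms: none
Why: Base-mediated 5-endo-dig oxa-Michael addition of the tertiary alkoxide to the ynone β-carbon forms the 3(2H)-furanone (O10–C3 bond); C10 is not involved.

**Step 14**
Reactants: 18
Product: 19, 2-[(2R)-5-(1-bromoethenyl)-2-methyl-3-oxo-2,3-dihydrofuran-2-yl]acetaldehyde (fragment E)
Conditions: TFA/H2O/CH2Cl2 (1:1:10), 0 °C
Reagents that add atoms: water, `O`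
Why: Acid hydrolysis of the dimethyl acetal releases the C8 aldehyde; the furanone enol ether survives brief mild acid.

**Step 15**
Reactants: 19 and 5
Product: 20, the (4R,5S)-trans-α-methylene-γ-lactone carrying the C8 (S)-carbinol: `C=C1C(=O)O[C@H](CO[Si](c2ccccc2)(c2ccccc2)C(C)(C)C)[C@H]1[C@@H](O)C[C@@]2(C)OC(C(Br)=C)=CC2=O`
Conditions: CrCl2 (4 equiv), THF, 23 °C
Reagents that add atoms: none (H at workup)
Why: Nozaki–Hiyama allylation at γ (SE2′) through a chair transition state with the ring-constrained E-allylchromium. The C6 substituent blocks one butenolide face, giving trans at C7; the chair gives anti at C7/C8. The exocyclic C11=C13 methylene forms in the same step; the vinyl bromide, furanone and TBDPS group are inert without Ni.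

**Step 16**
Reactants: 20
Product: 21, the C8 methacrylate of 20
Conditions: methacrylic acid, 2,4,6-Cl3C6H2COCl, Et3N, THF; then 20, DMAP, toluene, 23 °C
Reagents that add atoms: methacrylic acid, `CC(=C)C(=O)O`
Why: Yamaguchi esterification of the secondary C8 alcohol via a mixed anhydride, with retention of configuration at C8.

**Step 17**
Reactants: 21
Product: 22, the primary alcohol (TBDPS removed)
Conditions: HF·pyridine, pyridine/THF, 0→23 °C
Reagents that add atoms: none (H only)
Why: Fluoride deprotection under non-basic conditions avoids acyl migration of the methacrylate; no stereocentre is touched.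

**Step 18**
Reactants: 22
Product: 23, the C5 aldehyde
Conditions: Dess–Martin periodinane, NaHCO3, CH2Cl2, 23 °C
Reagents that add atoms: none
Why: Mild, buffered oxidation of the primary alcohol gives the α-oxy aldehyde without epimerising C6; use immediately.

**Step 19**
Reactants: 23
Product: 24, isogoiazensolide
Conditions: CrCl2 (10 equiv), NiCl2 (0.1 equiv), DMF, 0.003 M (syringe-pump addition), 23 °C
Reagents that add atoms: none (H at workup)
Why: Intramolecular NHK alkenylation (Ni-catalysed vinyl–Cr formation, then addition) closes the 10-membered ring. The new C5 carbinol is set by Felkin–Anh attack on the α-acyloxy aldehyde, which gives the C5/C6 anti relationship of the target.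

---

**Compound list**

1 | (S)-5-(hydroxymethyl)furan-2(5H)-one | `O=C1C=C[C@@H](CO)O1` | starting material
2 | (S)-5-[(TBDPS-oxy)methyl]furan-2(5H)-one | `O=C1C=C[C@@H](CO[Si](c2ccccc2)(c2ccccc2)C(C)(C)C)O1` | intermediate
3 | (S)-3-bromo-5-[(TBDPS-oxy)methyl]furan-2(5H)-one | `O=C1C(Br)=C[C@@H](CO[Si](c2ccccc2)(c2ccccc2)C(C)(C)C)O1` | intermediate
4 | (S)-5-[(TBDPS-oxy)methyl]-3-methylfuran-2(5H)-one | `CC1=C[C@@H](CO[Si](c2ccccc2)(c2ccccc2)C(C)(C)C)OC1=O` | intermediate
5 | (S)-3-(bromomethyl)-5-[(TBDPS-oxy)methyl]furan-2(5H)-one | `BrCC1=C[C@@H](CO[Si](c2ccccc2)(c2ccccc2)C(C)(C)C)OC1=O` | intermediate (fragment W)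
6 | pyruvic acid | `CC(=O)C(=O)O` | starting material
7 | N-methoxy-N-methyl-2-oxopropanamide | `CC(=O)C(=O)N(C)OC` | intermediate
8 | S-tert-butyl ethanethioate | `CC(=O)SC(C)(C)C` | starting material
9 | {[1-(tert-butylsulfanyl)ethenyl]oxy}trimethylsilane | `C=C(O[Si](C)(C)C)SC(C)(C)C` | intermediate
10 | S-tert-butyl (3R)-3-hydroxy-4-[methoxy(methyl)amino]-3-methyl-4-oxobutanethioate | `CC(C)(C)SC(=O)C[C@@](C)(O)C(=O)N(C)OC` | intermediate
11 | (2R)-2-hydroxy-N-methoxy-N,2-dimethyl-4-oxobutanamide | `O=CC[C@@](C)(O)C(=O)N(C)OC` | intermediate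
12 | (2R)-4,4-dimethoxy-2-hydroxy-N-methoxy-N,2-dimethylbutanamide | `COC(OC)C[C@@](C)(O)C(=O)N(C)OC` | intermediate
13 | 1,1-dibromoethene | `C=C(Br)Br` | starting material
14 | ethynyltrimethylsilane | `C#C[Si](C)(C)C` | starting material
15 | (3-bromobut-3-en-1-yn-1-yl)trimethylsilane | `C=C(Br)C#C[Si](C)(C)C` | intermediate
16 | 2-bromobut-1-en-3-yne | `C=C(Br)C#C` | intermediate
17 | (3R)-7-bromo-3-hydroxy-1,1-dimethoxy-3-methyloct-7-en-5-yn-4-one | `COC(OC)C[C@@](C)(O)C(=O)C#CC(Br)=C` | intermediate
18 | (2R)-5-(1-bromoethenyl)-2-(2,2-dimethoxyethyl)-2-methylfuran-3(2H)-one | `COC(OC)C[C@@]1(C)OC(C(Br)=C)=CC1=O` | intermediate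
19 | 2-[(2R)-5-(1-bromoethenyl)-2-methyl-3-oxo-2,3-dihydrofuran-2-yl]acetaldehyde | `O=CC[C@@]1(C)OC(C(Br)=C)=CC1=O` | intermediate (fragment E)
20 | (4R,5S)-4-[(1S)-2-[(2R)-5-(1-bromoethenyl)-2-methyl-3-oxo-2,3-dihydrofuran-2-yl]-1-hydroxyethyl]-5-[(TBDPS-oxy)methyl]-3-methylideneoxolan-2-one | `C=C1C(=O)O[C@H](CO[Si](c2ccccc2)(c2ccccc2)C(C)(C)C)[C@H]1[C@@H](O)C[C@@]2(C)OC(C(Br)=C)=CC2=O` | intermediate
21 | C8-O-methacrylate of 20 | `C=C1C(=O)O[C@H](CO[Si](c2ccccc2)(c2ccccc2)C(C)(C)C)[C@H]1[C@@H](OC(=O)C(C)=C)C[C@@]2(C)OC(C(Br)=C)=CC2=O` | intermediate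
22 | desilylated primary alcohol of 21 | `C=C1C(=O)O[C@H](CO)[C@H]1[C@@H](OC(=O)C(C)=C)C[C@@]2(C)OC(C(Br)=C)=CC2=O` | intermediate
23 | C5 aldehyde of 22 | `C=C1C(=O)O[C@H](C=O)[C@H]1[C@@H](OC(=O)C(C)=C)C[C@@]2(C)OC(C(Br)=C)=CC2=O` | intermediate
24 | isogoiazensolide | `C=C(C)C(=O)O[C@H]1C[C@@]2(C)OC(=CC2=O)C(=C)[C@@H](O)[C@H]2OC(=O)C(=C)[C@@H]21` | target

---

**Total step count:** 19.
**Longest linear sequence:** 12 (6→7→8→9→12→13→14→15→16→17→18→19), which is 0.63 of the total.

**Three steps most likely to fail, each with a fallback that changes the approach**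
1. **Step 19 (10-membered NHK ring closure; C5 selectivity; Cr/Ni tolerance of the Michael acceptors).**
   - Fallback: reverse the order of the two Cr reactions.
   - First add the vinyl-Cr intermolecularly to an acyclic C5 aldehyde.
   - Then close the ring by macro-allylation (C7–C8) of a 3-(bromomethyl)butenolide tethered to the C8 aldehyde.
   - If C5 comes out wrong, oxidise to the enone and reduce with CBS (whichever catalyst antipode gives 5R).
2. **Step 15 (Cr-allylation diastereocontrol; mismatched 1,3-induction from C10; aldehyde sensitivity to β-elimination).**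
   - Fallback: make the allylboronate from 5 (Pd/B2pin2) and use thermal allylboration.
   - Alternatively, use Seebach 1,4-addition of the C8 dithiane anion to butenolide 2, then α-methylenation.
3. **Step 7 (Cu-box aldol on the untested Weinreb pyruvamide).**
   - Fallback: use methyl pyruvate (precedented), carry the ester through Steps 8–9, then form the Weinreb amide.
   - Alternatively, set C10 by Sharpless asymmetric epoxidation of methallyl alcohol and open the epoxide with a C8 nucleophile.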